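**Assumptions (one line each)**
- The target is the open 2‑hydroxy‑5‑ketone as drawn; the free compound may equilibrate with its 2,5‑hemiketal.
- Germacrane numbering is used throughout: ring C1–C10, lactone carbons C11–C13, C14 = methyl on C10, C15 = methyl on C4. The target is (2S,4S,6S,7R,8R,9S,10S): 2‑OH, 4‑Me, 5‑oxo, 6‑OiBu, 12,8‑olide, 9‑OiBu, 10‑OH/Me.
- Compound 1 is bought as the (R)‑tosylate (D‑glutamic acid series; one step, TsCl/pyridine, from the commercial hydroxymethyl lactone if needed).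

**Retrosynthetic overview**
1. Target ⇐ desilylation ⇐ 9‑O‑acylation ⇐ syn‑dihydroxylation of E‑C9=C10 ⇐ oxidative 12,8‑lactonisation.
2. Key step: anionic oxy‑Cope [3,3] of a 1,2‑dialkenylcyclohexanol. It breaks C5–C10, forms C7–C8, sets C7/C8, and gives the E‑C9=C10 alkene and the C5 enolate (trapped as 6‑OiBu).
3. Cope substrate ⇐ bicyclic keto‑lactone 3: ketone + dienyl‑metal; lactone → lactol → (E)‑vinyl iodide → (E)‑enol ether.
4. 3 ⇐ (R)‑γ‑tosyloxymethyl‑γ‑butyrolactone by C‑acylation/methylation and intramolecular enolate alkylation; the bridge locks the quaternary carbon to the bought C2 centre.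
5. Ring order: γ‑lactone template (bought, later opened) → cyclohexanone → ten‑membered carbocycle by [3,3] → α‑methylene‑γ‑lactone last.

**Route**

Step 1
Reactants: 1, (R)‑5‑(tosyloxymethyl)dihydrofuran‑2(3H)‑one
Product: 2, (3S,5R)‑3‑methyl‑3‑propanoyl‑5‑(tosyloxymethyl)dihydrofuran‑2(3H)‑one (propanoyl cis to CH2OTs)
Conditions: LiHMDS (2.1 equiv), THF, −78 °C; N‑propanoylimidazole; then MeI, DMPU, −78 → 23 °C
Reagents that add atoms: N‑propanoylimidazole, CCC(=O)n1ccnc1; iodomethane, CI
Why: Claisen C‑acylation of the lactone enolate, then C‑methylation of the β‑keto‑lactone enolate anti to the γ‑CH2OTs group (1,3‑induction), which creates the quaternary carbon (future C10) with the acyl group cis to CH2OTs.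

Step 2
Reactants: 2
Product: 3, (1S,3S,5S)‑1,3‑dimethyl‑6‑oxabicyclo[3.2.1]octane‑2,7‑dione
Conditions: NaHMDS, n‑Bu4NI (cat.), THF, −78 → 40 °C; DBU (cat.) to equilibrate C3
Reagents that add atoms: none
Why: Intramolecular ketone‑enolate C‑alkylation (6‑(enolendo)‑exo‑tet) closes the cyclohexanone; only the cis isomer can bridge, so the quaternary centre is fixed by the bought stereocentre, and the enolisable C3 methyl (future C4, S) settles exo/equatorial.

Step 3
Reactants: 4, 2‑bromoprop‑2‑en‑1‑ol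
Product: 5, 2‑bromoallyl 4‑methoxybenzyl ether
Conditions: NaH, PMBCl, n‑Bu4NI, THF, 0 → 23 °C
Reagents that add atoms: 4‑methoxybenzyl chloride, COc1ccc(CCl)cc1
Why: Williamson etherification protects the future C12 hydroxyl.

Step 4
Reactants: 5; 6, (E)‑1,2‑bis(tributylstannyl)ethene (2.5 equiv)
Product: 7, (E)‑tributyl{3‑[(4‑methoxybenzyloxy)methyl]buta‑1,3‑dien‑1‑yl}stannane
Conditions: Pd(PPh3)4 (5 mol %), toluene, 90 °C
Reagents that add atoms: none
Why: Mono‑Stille coupling with retention of E geometry gives the C6=C7/C11(=C13)/C12 unit as a dienylstannane.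

Step 5
Reactants: 3; 7
Product: 8, 2‑hydroxy‑1,3‑dimethyl‑2‑[(E)‑3‑(PMB‑oxymethyl)buta‑1,3‑dienyl]‑6‑oxabicyclo[3.2.1]octan‑7‑one (dienyl anti to the lactone bridge, cis to both methyls)
Conditions: 7, n‑BuLi, THF, −78 °C; CeCl3; then 3, −78 °C; AcOH quench at −78 °C
Reagents that add atoms: none
Why: Sn–Li exchange and organocerium 1,2‑addition to the ketone (not the lactone) from the exo face; this carbinol centre is destroyed in Step 10, where either epimer would give the same C7/C8 configuration.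

Step 6
Reactants: 8
Product: 9, the corresponding bridged lactol (7‑hydroxy, anomer mixture)
Conditions: DIBAL‑H (2.5 equiv), CH2Cl2, −78 °C
Reagents that add atoms: none
Why: Partial reduction of the γ‑lactone stops at the bicyclic hemiacetal.

Step 7
Reactants: 9
Product: 10, 1‑[(E)‑3‑(PMB‑oxymethyl)buta‑1,3‑dienyl]‑2‑[(E)‑2‑iodovinyl]‑2,6‑dimethylcyclohexane‑1,4‑diol (iodovinyl cis to 4‑OH, trans to the dienyl and to both methyls)
Conditions: CrCl2, CHI3, THF, 0 → 23 °C
Reagents that add atoms: iodoform, IC(I)I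
Why: Takai iodo‑olefination of the open γ‑hydroxy‑aldehyde form gives the E‑vinyl iodide (adds C8) and frees the C2 hydroxyl.

Step 8
Reactants: 10
Product: 11, the 4‑O‑TBS ether of 10 (germacrane C2‑OTBS)
Conditions: TBSCl, imidazole, DMF, 23 °C
Reagents that add atoms: TBSCl, CC(C)(C)[Si](C)(C)Cl
Why: Selective silylation of the secondary alcohol; the tertiary allylic alcohol does not react.

Step 9
Reactants: 11
Product: 12, the (E)‑2‑(4‑methoxybenzyloxy)vinyl analogue of 11
Conditions: CuI (10 mol %), 3,4,7,8‑tetramethyl‑1,10‑phenanthroline, Cs2CO3, PMBOH (3 equiv), toluene, 80 °C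
Reagents that add atoms: 4‑methoxybenzyl alcohol, COc1ccc(CO)cc1
Why: Cu‑catalysed Ullmann‑type C–O coupling of the vinyl iodide with retention of E geometry installs the C8 oxygen as an enol ether.

Step 10
Reactants: 12
Product: 13, (9E)‑2‑OTBS‑5‑oxo‑6‑isobutyryloxy‑8,12‑bis(PMB‑oxy)germacra‑9,11(13)‑diene
Conditions: KH, 18‑crown‑6, THF, 0 → 23 °C; then (±)‑2‑(phenylsulfonyl)‑3‑phenyloxaziridine, −78 °C; then (i‑PrCO)2O, DMAP, −78 → 0 °C
Reagents that add atoms: racemic Davis oxaziridine, O=S(=O)(c1ccccc1)N1OC1c1ccccc1; isobutyric anhydride, CC(C)C(=O)OC(=O)C(C)C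
Why: Anionic oxy‑Cope [3,3] rearrangement through the chair transition state of the ring‑flipped conformer (both E‑alkenyl groups equatorial) transfers the C10 configuration to C7 (R) and C8 (S) and gives the E‑C9=C10 alkene and the C5 enolate; the enolate is hydroxylated on its exposed outer face (6S) and acylated in situ.

Step 11
Reactants: 13
Product: 14, the 8,12‑diol
Conditions: DDQ, CH2Cl2/pH 7 buffer, 0 °C
Reagents that add atoms: none
Why: Oxidative cleavage of both PMB ethers; TBS ether, isobutyrate and alkenes survive.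

Step 12
Reactants: 14
Product: 15, (9E)‑2‑OTBS‑5‑oxo‑6‑isobutyryloxy‑germacra‑9,11(13)‑dien‑12,8‑olide (trans‑fused)
Conditions: TEMPO (cat.), PhI(OAc)2, CH2Cl2, 23 °C
Reagents that add atoms: none
Why: Selective oxidation of the primary allylic alcohol to the enal, lactol formation with 8‑OH and further oxidation give the α‑methylene‑γ‑butyrolactone; 6‑O is already acylated, so only the 12,8‑olide can form.

Step 13
Reactants: 15
Product: 16, the 9,10‑diol (9S,10S)
Conditions: OsO4 (5 mol %), NMO, acetone/H2O, 0 °C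
Reagents that add atoms: OsO4, O=[Os](=O)(=O)=O; NMO, C[N+]1([O-])CCOCC1; water, O
Why: Upjohn syn‑dihydroxylation of the strained, electron‑rich E‑trisubstituted ring alkene (the α‑methylene lactone is electron‑poor) from the outer face of the conformer set by the Cope step; syn addition to the E‑alkene gives 9S,10S.

Step 14
Reactants: 16
Product: 17, 2‑O‑TBS derivative of the target
Conditions: (i‑PrCO)2O, DMAP, Et3N, CH2Cl2, 0 → 23 °C
Reagents that add atoms: isobutyric anhydride, CC(C)C(=O)OC(=O)C(C)C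
Why: DMAP‑catalysed acylation of the only secondary hydroxyl (C9); the tertiary 10‑OH does not react.

Step 15
Reactants: 17
Product: 18, the target
Conditions: HF·pyridine, THF/pyridine, 0 → 23 °C
Reagents that add atoms: none
Why: Fluoride desilylation of the secondary TBS ether; esters, ketone and methylene lactone are stable.

**Compound list**
1 | (R)‑5‑(tosyloxymethyl)dihydrofuran‑2(3H)‑one | O=C1CC[C@H](COS(=O)(=O)c2ccc(C)cc2)O1 | starting material
2 | (3S,5R)‑3‑methyl‑3‑propanoyl‑5‑(tosyloxymethyl)dihydrofuran‑2(3H)‑one | CCC(=O)[C@]1(C)C[C@H](COS(=O)(=O)c2ccc(C)cc2)OC1=O | intermediate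
3 | (1S,3S,5S)‑1,3‑dimethyl‑6‑oxabicyclo[3.2.1]octane‑2,7‑dione | O=C1O[C@@H]2C[C@@]1(C)C(=O)[C@@H](C)C2 | intermediate
4 | 2‑bromoprop‑2‑en‑1‑ol | OCC(Br)=C | starting material
5 | 2‑bromoallyl 4‑methoxybenzyl ether | C=C(Br)COCc1ccc(OC)cc1 | intermediate
6 | (E)‑1,2‑bis(tributylstannyl)ethene | CCCC[Sn](CCCC)(CCCC)/C=C/[Sn](CCCC)(CCCC)CCCC | starting material
7 | (E)‑tributyl{3‑[(4‑methoxybenzyloxy)methyl]buta‑1,3‑dien‑1‑yl}stannane | CCCC[Sn](CCCC)(CCCC)/C=C/C(=C)COCc1ccc(OC)cc1 | intermediate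
8 | bicyclic lactone tertiary alcohol (dienyl exo) | O=C1O[C@@H]2C[C@@]1(C)[C@@](O)(/C=C/C(=C)COCc3ccc(OC)cc3)[C@@H](C)C2 | intermediate
9 | bridged lactol of 8 (anomer mixture) | OC1O[C@@H]2C[C@@]1(C)[C@@](O)(/C=C/C(=C)COCc3ccc(OC)cc3)[C@@H](C)C2 | intermediate
10 | (E)‑iodovinyl cyclohexane‑1,4‑diol | O[C@@H]1C[C@](C)(/C=C/I)[C@@](O)(/C=C/C(=C)COCc2ccc(OC)cc2)[C@@H](C)C1 | intermediate
11 | 4‑O‑TBS ether of 10 | CC(C)(C)[Si](C)(C)O[C@@H]1C[C@](C)(/C=C/I)[C@@](O)(/C=C/C(=C)COCc2ccc(OC)cc2)[C@@H](C)C1 | intermediate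
12 | (E)‑PMB enol ether (oxy‑Cope substrate) | CC(C)(C)[Si](C)(C)O[C@@H]1C[C@](C)(/C=C/OCc2ccc(OC)cc2)[C@@](O)(/C=C/C(=C)COCc2ccc(OC)cc2)[C@@H](C)C1 | intermediate
13 | (9E)‑2‑OTBS‑5‑oxo‑6‑OiBu‑8,12‑bis(OPMB)germacra‑9,11(13)‑diene | O=C1[C@@H](OC(=O)C(C)C)[C@H](C(=C)COCc2ccc(OC)cc2)[C@@H](OCc2ccc(OC)cc2)/C=C(\C)C[C@@H](O[Si](C)(C)C(C)(C)C)C[C@@H]1C | intermediate
14 | 8,12‑diol | O=C1[C@@H](OC(=O)C(C)C)[C@H](C(=C)CO)[C@@H](O)/C=C(\C)C[C@@H](O[Si](C)(C)C(C)(C)C)C[C@@H]1C | intermediate
15 | (9E)‑2‑OTBS‑5‑oxo‑6‑OiBu‑germacra‑9,11(13)‑dien‑12,8‑olide | O=C1O[C@H]2/C=C(\C)C[C@@H](O[Si](C)(C)C(C)(C)C)C[C@H](C)C(=O)[C@@H](OC(=O)C(C)C)[C@@H]2C1=C | intermediate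
16 | 9,10‑diol of 15 | O=C1O[C@H]2[C@H](O)[C@@](C)(O)C[C@@H](O[Si](C)(C)C(C)(C)C)C[C@H](C)C(=O)[C@@H](OC(=O)C(C)C)[C@@H]2C1=C | intermediate
17 | 2‑O‑TBS derivative of the target | O=C1O[C@H]2[C@H](OC(=O)C(C)C)[C@@](C)(O)C[C@@H](O[Si](C)(C)C(C)(C)C)C[C@H](C)C(=O)[C@@H](OC(=O)C(C)C)[C@@H]2C1=C | intermediate
18 | target | C=C1C(=O)O[C@@H]2[C@@H]1[C@H](OC(=O)C(C)C)C(=O)[C@@H](C)C[C@H](O)C[C@](C)(O)[C@H]2OC(=O)C(C)C | target

**Totals**
- Total steps: 15.
- Longest linear sequence: 13 (Steps 1, 2, 5–15).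

**Three steps most likely to fail, with fallbacks**
1. Step 10 (oxy‑Cope, hydroxylation, acylation). The rearrangement must go through the less populated diequatorial chair (syn‑diaxial methyls), and the C6 configuration relies on outer‑face attack on the medium‑ring enolate. Fallback for a wrong C6 epimer: protonate the enolate or isolate the 6‑epi alcohol, then invert with isobutyric acid under Mitsunobu conditions, which installs the ester directly. Fallback if ring expansion fails: close the ten‑membered ring by an intramolecular Cr(II)/Barbier allylation forming C7–C8 from an acyclic aldehyde and 2‑(bromomethyl)acrylate.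
2. Step 2 (bicyclisation). O‑alkylation or tosylate elimination could compete with C‑alkylation. Fallback: reverse the bond construction. Displace the tosylate with a propionate enolate, methylate the lactone α‑carbon, then close the ring by Dieckmann‑type acylation of the lactone enolate onto the side‑chain ester (forms C5–C10 instead of C3–C4).
3. Step 13 (dihydroxylation). Facial selectivity on the macrocycle and chemoselectivity against the methylene lactone are not guaranteed. Fallback: dihydroxylate diol 14 before lactonisation with stoichiometric OsO4·TMEDA directed by the free allylic 8‑OH, which lies on the required outer face, then lactonise.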